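The route builds ring B last, on the pre-formed depside ester, by disconnecting across C1'–C2', C2'–C3' and C4'–C5'. The feature exploited is the contiguous C2' hydroxyl, C3' carbon substituent and C4' methoxyl of ring B, which correspond to a ketene carbonyl, an alkyne substituent and an ynol ether oxygen. In one operation a vinylketene/methoxyalkyne benzannulation forms these three bonds and delivers the fully substituted aromatic ring B already attached to ring A. The precursor is the acid chloride of the ring A (C2 benzyl ether) half-ester of (Z)-3-methylglutaconic acid, paired with silyl-protected 3-methoxyprop-2-yn-1-ol. Desilylation, two oxidations and hydrogenolysis then give the target.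

Key step: step 8

Remark on the chemistry: commercial 3-methylglutaconic acid is taken as the E isomer; a Z or mixed sample would serve equally in step 4, since both close to the same cyclic anhydride.
Labels: ring A is the methyl benzoate ring (C1–C6, depside oxygen on C4), ring B is the acyl ring (C1'–C6', ester carbonyl on C1'), and Ar is 3-(benzyloxy)-4-(methoxycarbonyl)-2,5-dimethylphenyl (ring A attached through its C4 oxygen). The target has no stereocentre; the only stereochemical element handled is the alkene geometry of 7, 8 and 14.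

**Step 1**
Reactants: 1 methyl 2,4-dihydroxy-3,6-dimethylbenzoate
Product: 2 methyl 4-(allyloxy)-2-hydroxy-3,6-dimethylbenzoate
Conditions: allyl bromide (1.1 equiv), K2CO3, acetone, reflux
Reagents that add atoms: allyl bromide, C=CCBr
Why: Williamson etherification should be selective for the C4 hydroxyl, because the C2 hydroxyl is hydrogen-bonded to the ester carbonyl and is the weaker acid and nucleophile under mild carbonate conditions.

**Step 2**
Reactants: 2 methyl 4-(allyloxy)-2-hydroxy-3,6-dimethylbenzoate
Product: 3 methyl 4-(allyloxy)-2-(benzyloxy)-3,6-dimethylbenzoate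
Conditions: BnBr, K2CO3, DMF, 60 °C
Reagents that add atoms: benzyl bromide, BrCc1ccccc1
Why: With C4 blocked, the chelated C2 phenol should be benzylated under more forcing Williamson conditions, far below the temperature at which the allyl aryl ether would undergo Claisen rearrangement.

**Step 3**
Reactants: 3 methyl 4-(allyloxy)-2-(benzyloxy)-3,6-dimethylbenzoate
Product: 4 methyl 2-(benzyloxy)-4-hydroxy-3,6-dimethylbenzoate
Conditions: Pd(PPh3)4 (3 mol %), morpholine, THF, rt
Reagents that add atoms: none
Why: Allyl transfer to morpholine catalysed by zerovalent palladium (Tsuji–Trost deallylation) should free the C4 phenol without touching the benzyl ether or the methyl ester.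

**Step 4**
Reactants: 5 (E)-3-methylglutaconic acid
Product: 6 3-methylglutaconic anhydride
Conditions: Ac2O, 70 °C; evaporate, recrystallise
Reagents that add atoms: none
Why: Cyclodehydration with acetic anhydride should give the six-membered anhydride, the mixed-anhydride intermediate equilibrating E to Z through its dienol so that the E acid also closes.

**Step 5**
Reactants: 4 methyl 2-(benzyloxy)-4-hydroxy-3,6-dimethylbenzoate, 6 3-methylglutaconic anhydride
Product: 7 (2Z)-5-(Ar-oxy)-3-methyl-5-oxopent-2-enoic acid
Conditions: Et3N (1.1 equiv), DMAP (10 mol %), CH2Cl2, −20 °C → rt; cold 1 M HCl work-up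
Reagents that add atoms: none
Why: DMAP-catalysed anhydride opening by the C4 phenol should occur at the more electrophilic non-conjugated carbonyl, and opening of the ring necessarily leaves the new ester arm and the free conjugated acid cis across the C=C (Z).

**Step 6**
Reactants: 7 (2Z)-5-(Ar-oxy)-3-methyl-5-oxopent-2-enoic acid
Product: 8 methyl 2-(benzyloxy)-4-{[(3Z)-5-chloro-3-methyl-5-oxopent-3-enoyl]oxy}-3,6-dimethylbenzoate
Conditions: (COCl)2 (1.5 equiv), DMF (cat.), CH2Cl2, 0 °C → rt; concentrate and use crude
Reagents that add atoms: oxalyl chloride, ClC(=O)C(=O)Cl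
Why: Acid chloride formation by Vilsmeier-type activation is base-free and should leave the aryl ester, the benzyl ether and the Z alkene untouched.

**Step 7**
Reactants: 9 trichloroethylene
Product: 13 tert-butyl[(3-methoxyprop-2-yn-1-yl)oxy]dimethylsilane, via (E)-1,2-dichloro-1-methoxyethene 10 (not isolated), via lithium methoxyacetylide 11 (not isolated), via lithium 3-methoxyprop-2-yn-1-olate 12 (not isolated)
Conditions: KH, MeOH, THF, 0 °C, then 9, −50 °C → rt; n-BuLi (2.2 equiv), −78 → −40 °C; (CH2O)n, −40 °C → rt; TBSCl, imidazole (cat.), DMF, 0 °C → rt; NaHCO3 work-up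
Reagents that add atoms: methanol, CO; formaldehyde (from paraformaldehyde), C=O; tert-butyldimethylsilyl chloride, CC(C)(C)[Si](C)(C)Cl
Why: Methoxide adds to dichloroacetylene formed in the flask, n-BuLi then effects elimination and Li–Cl exchange to the lithium alkoxyacetylide (the trichloroethylene route to ynol ethers), which adds to formaldehyde, and silylating the alkoxide in the same flask avoids isolating the rearrangement-prone propargylic alcohol.

**Step 8**
Reactants: 8 methyl 2-(benzyloxy)-4-{[(3Z)-5-chloro-3-methyl-5-oxopent-3-enoyl]oxy}-3,6-dimethylbenzoate, 13 tert-butyl[(3-methoxyprop-2-yn-1-yl)oxy]dimethylsilane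
Product: 18 methyl 2-(benzyloxy)-4-{[3-({[tert-butyl(dimethyl)silyl]oxy}methyl)-2-hydroxy-4-methoxy-6-methylbenzoyl]oxy}-3,6-dimethylbenzoate, via vinylketene 14 (not isolated), via cyclobutenone 15 (not isolated), via dienylketene 16 (not isolated), via cyclohexadienone 17 (not isolated)
Conditions: 13 (2.5 equiv), Et3N (1.3 equiv), toluene, slow addition of 8 at 0 °C → rt; then 90 °C
Reagents that add atoms: none
Why: Et3N removes HCl across four atoms of 8 (the acidic CH2 between aryl ester and alkene is deprotonated) to give vinylketene 14, whose ketene C=C adds the ynol ether by [2+2] cycloaddition (C2'–C3' and C4'–C5') to cyclobutenone 15; on warming 15 opens in a four-electron electrocyclic step to dienylketene 16, which closes by six-electron electrocyclization (C1'–C2') to dienone 17 and tautomerizes to phenol 18. The closest known reaction type is the Danheiser benzannulation of vinylketenes with alkoxyalkynes, joined to the standard amine-induced 1,4-dehydrochlorination of unsaturated acid chlorides to vinylketenes. Ring B is closed by a thermal disrotatory 6π electrocyclization of the dienylketene, fed by the reversible 4π opening of 15, so that only the isomer with the alkenyl arm cis to the ketene is drained. No stereocentre is formed in 18, because the sp3 carbons of 15 and 17 are erased by ring opening and enolization. Regiochemistry is the selectivity needed: the alkyne carbon remote from OMe is the nucleophilic one and bonds to the electrophilic ketene carbonyl carbon, which places CH2OTBS at C3' between OH and OMe, and the CH2 of 8 is far more acidic than its CH3, so the ester-bearing terminus becomes C1'. The Z geometry of 8 should help as well, since allylic 1,3-strain against the cis COCl turns the aryl ester outward during deprotonation, leaving it trans to the ketene, where it cannot close onto it through oxygen to a 2-pyranone.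

**Step 9**
Reactants: 18 methyl 2-(benzyloxy)-4-{[3-({[tert-butyl(dimethyl)silyl]oxy}methyl)-2-hydroxy-4-methoxy-6-methylbenzoyl]oxy}-3,6-dimethylbenzoate
Product: 19 methyl 2-(benzyloxy)-4-{[2-hydroxy-3-(hydroxymethyl)-4-methoxy-6-methylbenzoyl]oxy}-3,6-dimethylbenzoate
Conditions: TBAF (1.1 equiv), AcOH (1.1 equiv), THF, 0 °C → rt
Reagents that add atoms: none
Why: Fluoride-induced desilylation cleaves the primary benzylic silyl ether, and acetic acid buffering keeps the medium near neutral so that the depside ester and the salicyl alcohol should survive.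

**Step 10**
Reactants: 19 methyl 2-(benzyloxy)-4-{[2-hydroxy-3-(hydroxymethyl)-4-methoxy-6-methylbenzoyl]oxy}-3,6-dimethylbenzoate
Product: 20 methyl 2-(benzyloxy)-4-[(3-formyl-2-hydroxy-4-methoxy-6-methylbenzoyl)oxy]-3,6-dimethylbenzoate
Conditions: activated MnO2 (excess), CH2Cl2, rt
Reagents that add atoms: none
Why: Benzylic oxidation with MnO2 should take the electron-rich benzylic alcohol to the hydrogen-bonded salicylaldehyde without over-oxidation and without touching the phenol or the esters.

**Step 11**
Reactants: 20 methyl 2-(benzyloxy)-4-[(3-formyl-2-hydroxy-4-methoxy-6-methylbenzoyl)oxy]-3,6-dimethylbenzoate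
Product: 21 3-[(Ar-oxy)carbonyl]-2-hydroxy-6-methoxy-4-methylbenzoic acid
Conditions: NaClO2, NaH2PO4, 2-methyl-2-butene (excess), t-BuOH/THF/H2O, 0 °C → rt
Reagents that add atoms: sodium chlorite, [Na+].[O-]Cl=O
Why: Pinnick oxidation should convert the aryl aldehyde into the acid under buffered conditions, with 2-methyl-2-butene scavenging HOCl so that the electron-rich ring B is not chlorinated.

**Step 12**
Reactants: 21 3-[(Ar-oxy)carbonyl]-2-hydroxy-6-methoxy-4-methylbenzoic acid
Product: 22 2-hydroxy-3-{[3-hydroxy-4-(methoxycarbonyl)-2,5-dimethylphenoxy]carbonyl}-6-methoxy-4-methylbenzoic acid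
Conditions: H2 (1 atm), Pd/C (10 %), EtOAc, rt
Reagents that add atoms: none
Why: Hydrogenolysis over Pd/C should remove the benzyl ether as toluene, nothing else in the molecule being reducible at one atmosphere and room temperature.

**Compound list**

1 | methyl 2,4-dihydroxy-3,6-dimethylbenzoate | COC(=O)c1c(C)cc(O)c(C)c1O | starting material
2 | methyl 4-(allyloxy)-2-hydroxy-3,6-dimethylbenzoate | COC(=O)c1c(C)cc(OCC=C)c(C)c1O | intermediate
3 | methyl 4-(allyloxy)-2-(benzyloxy)-3,6-dimethylbenzoate | COC(=O)c1c(C)cc(OCC=C)c(C)c1OCc1ccccc1 | intermediate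
4 | methyl 2-(benzyloxy)-4-hydroxy-3,6-dimethylbenzoate | COC(=O)c1c(C)cc(O)c(C)c1OCc1ccccc1 | intermediate
5 | (E)-3-methylglutaconic acid, (2E)-3-methylpent-2-enedioic acid | OC(=O)/C=C(C)/CC(=O)O | starting material
6 | 3-methylglutaconic anhydride, 4-methyl-2H-pyran-2,6(3H)-dione | CC1=CC(=O)OC(=O)C1 | intermediate
7 | (2Z)-5-(Ar-oxy)-3-methyl-5-oxopent-2-enoic acid (ring A C4–O half-ester on the CH2 carboxyl) | COC(=O)c1c(C)cc(OC(=O)C/C(C)=C\C(=O)O)c(C)c1OCc1ccccc1 | intermediate
8 | methyl 2-(benzyloxy)-4-{[(3Z)-5-chloro-3-methyl-5-oxopent-3-enoyl]oxy}-3,6-dimethylbenzoate (acid chloride of 7) | COC(=O)c1c(C)cc(OC(=O)C/C(C)=C\C(=O)Cl)c(C)c1OCc1ccccc1 | intermediate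
9 | trichloroethylene | ClC=C(Cl)Cl | starting material
10 | (E)-1,2-dichloro-1-methoxyethene | CO/C(Cl)=C\Cl | intermediate (not isolated)
11 | lithium methoxyacetylide | [Li]C#COC | intermediate (not isolated)
12 | lithium 3-methoxyprop-2-yn-1-olate | [Li+].[O-]CC#COC | intermediate (not isolated)
13 | tert-butyl[(3-methoxyprop-2-yn-1-yl)oxy]dimethylsilane | COC#CCO[Si](C)(C)C(C)(C)C | intermediate
14 | vinylketene, methyl 2-(benzyloxy)-3,6-dimethyl-4-{[(2E)-3-methyl-5-oxopenta-2,4-dienoyl]oxy}benzoate | COC(=O)c1c(C)cc(OC(=O)/C=C(C)/C=C=O)c(C)c1OCc1ccccc1 | intermediate (not isolated)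
15 | cyclobutenone (racemic), Ar (2E)-3-[3-({[tert-butyl(dimethyl)silyl]oxy}methyl)-2-methoxy-4-oxocyclobut-2-en-1-yl]but-2-enoate | COC(=O)c1c(C)cc(OC(=O)/C=C(C)/C2C(=O)C(CO[Si](C)(C)C(C)(C)C)=C2OC)c(C)c1OCc1ccccc1 | intermediate (not isolated)
16 | dienylketene, Ar (2E,4E)-6-({[tert-butyl(dimethyl)silyl]oxy}methyl)-5-methoxy-3-methyl-7-oxohepta-2,4,6-trienoate | COC(=O)c1c(C)cc(OC(=O)/C=C(C)/C=C(OC)\C(CO[Si](C)(C)C(C)(C)C)=C=O)c(C)c1OCc1ccccc1 | intermediate (not isolated)
17 | cyclohexadienone (racemic at C1'), Ar 3-({[tert-butyl(dimethyl)silyl]oxy}methyl)-4-methoxy-6-methyl-2-oxocyclohexa-3,5-diene-1-carboxylate | COC(=O)c1c(C)cc(OC(=O)C2C(C)=CC(OC)=C(CO[Si](C)(C)C(C)(C)C)C2=O)c(C)c1OCc1ccccc1 | intermediate (not isolated)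
18 | methyl 2-(benzyloxy)-4-{[3-({[tert-butyl(dimethyl)silyl]oxy}methyl)-2-hydroxy-4-methoxy-6-methylbenzoyl]oxy}-3,6-dimethylbenzoate | COC(=O)c1c(C)cc(OC(=O)c2c(C)cc(OC)c(CO[Si](C)(C)C(C)(C)C)c2O)c(C)c1OCc1ccccc1 | intermediate
19 | methyl 2-(benzyloxy)-4-{[2-hydroxy-3-(hydroxymethyl)-4-methoxy-6-methylbenzoyl]oxy}-3,6-dimethylbenzoate | COC(=O)c1c(C)cc(OC(=O)c2c(C)cc(OC)c(CO)c2O)c(C)c1OCc1ccccc1 | intermediate
20 | methyl 2-(benzyloxy)-4-[(3-formyl-2-hydroxy-4-methoxy-6-methylbenzoyl)oxy]-3,6-dimethylbenzoate | COC(=O)c1c(C)cc(OC(=O)c2c(C)cc(OC)c(C=O)c2O)c(C)c1OCc1ccccc1 | intermediate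
21 | 3-{[3-(benzyloxy)-4-(methoxycarbonyl)-2,5-dimethylphenoxy]carbonyl}-2-hydroxy-6-methoxy-4-methylbenzoic acid | COC(=O)c1c(C)cc(OC(=O)c2c(C)cc(OC)c(C(=O)O)c2O)c(C)c1OCc1ccccc1 | intermediate
22 | 2-hydroxy-3-{[3-hydroxy-4-(methoxycarbonyl)-2,5-dimethylphenoxy]carbonyl}-6-methoxy-4-methylbenzoic acid | COC(=O)c1c(C)cc(OC(=O)c2c(C)cc(OC)c(C(=O)O)c2O)c(C)c1O | target

**Totals**

Total step count: 12.
Longest linear sequence: 10 steps (steps 1, 2, 3, 5, 6, 8, 9, 10, 11, 12).

**Steps most likely to fail**

1. Step 8 (benzannulation).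
   - What may go wrong: the vinylketene may be consumed by amine-initiated dimerization or oligomerization faster than the alkyne intercepts it. Deprotonation may deliver part of the ketene with the ester cis to the cumulene, which would then close through oxygen. The thermal ring opening of the cyclobutenone may stall.
   - Fallback: it sets out from phenol 4 and comes back at aldehyde 20, so that steps 4–10 are bypassed. Compound 4 would be esterified with purchased 2-hydroxy-4-methoxy-6-methylbenzoic acid by carbodiimide coupling (DCC, toluene, rt), which tolerates the chelated ortho hydroxyl of the acid, to give methyl 2-(benzyloxy)-4-[(2-hydroxy-4-methoxy-6-methylbenzoyl)oxy]-3,6-dimethylbenzoate F1. Magnesium-mediated ortho-formylation of the ring B phenol (MgCl2, Et3N, paraformaldehyde, THF, reflux) can only take place at C3', the single free position ortho to the C2' hydroxyl, and should give 20. Steps 11 and 12 then follow unchanged.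

2. Step 5 (anhydride opening).
   - What may go wrong: the C–H acidic anhydride may self-condense under base, O-acylation by the hindered and electron-poor phenol may be slow or reversible, and base may shift the double bond and scramble the Z geometry that step 8 relies on.
   - Fallback: it sets out from acid 5 and phenol 4 and comes back at vinylketene 14. Acid-catalysed esterification of 5 with allyl alcohol (cat. H2SO4, rt) should be selective for the non-conjugated carboxyl and give (2E)-3-methyl-5-oxo-5-(prop-2-en-1-yloxy)pent-2-enoic acid F2. Base-free mixed-anhydride esterification of its conjugated carboxyl with 4 (trifluoroacetic anhydride, toluene, rt) would give 1-Ar 5-allyl (2E)-3-methylpent-2-enedioate F3. Deallylation with Pd(PPh3)4 and PhSiH3 in CH2Cl2 would give (3E)-5-(Ar-oxy)-3-methyl-5-oxopent-3-enoic acid F4, and oxalyl chloride with catalytic DMF would give (3E)-5-(Ar-oxy)-3-methyl-5-oxopent-3-enoyl chloride F5. Under the conditions of step 8, F5 loses HCl from the CH2 next to COCl and gives 14 with the E geometry carried over from 5.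

3. Step 6 (acid chloride).
   - What may go wrong: the Z acid chloride holds the ester carbonyl next to COCl and may cyclize onto it with loss of HCl, or it may lose HCl prematurely and oligomerize on concentration.
   - Fallback: it sets out from acid 7 and comes back at vinylketene 14, without an isolated acid chloride. Acid 7 would be activated in the benzannulation flask with 2-chloro-1-methylpyridinium iodide and Et3N in CH2Cl2 in the presence of 13. This forms 2-{[(2Z)-5-(Ar-oxy)-3-methyl-5-oxopent-2-enoyl]oxy}-1-methylpyridinium iodide F6, which eliminates 1-methyl-2-pyridone under Et3N to give 14. The solvent is then exchanged for toluene and the mixture heated as in step 8.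

**Further compounds**

F1 | step 8 | methyl 2-(benzyloxy)-4-[(2-hydroxy-4-methoxy-6-methylbenzoyl)oxy]-3,6-dimethylbenzoate | COC(=O)c1c(C)cc(OC(=O)c2c(C)cc(OC)cc2O)c(C)c1OCc1ccccc1
F2 | step 5 | (2E)-3-methyl-5-oxo-5-(prop-2-en-1-yloxy)pent-2-enoic acid | C=CCOC(=O)C/C(C)=C/C(=O)O
F3 | step 5 | 1-Ar 5-allyl (2E)-3-methylpent-2-enedioate | COC(=O)c1c(C)cc(OC(=O)/C=C(C)/CC(=O)OCC=C)c(C)c1OCc1ccccc1
F4 | step 5 | (3E)-5-(Ar-oxy)-3-methyl-5-oxopent-3-enoic acid | COC(=O)c1c(C)cc(OC(=O)/C=C(C)/CC(=O)O)c(C)c1OCc1ccccc1
F5 | step 5 | (3E)-5-(Ar-oxy)-3-methyl-5-oxopent-3-enoyl chloride | COC(=O)c1c(C)cc(OC(=O)/C=C(C)/CC(=O)Cl)c(C)c1OCc1ccccc1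
F6 | step 6 | 2-{[(2Z)-5-(Ar-oxy)-3-methyl-5-oxopent-2-enoyl]oxy}-1-methylpyridinium iodide | C[n+]1ccccc1OC(=O)/C=C(C)\CC(=O)Oc1cc(C)c(C(=O)OC)c(OCc2ccccc2)c1C.[I-]
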